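**Assumption:** the SMILES is taken as authoritative. It encodes the (3S,4S)-lactone with the 3-OH cis and the 3-benzyl group trans to the 4-benzyl group. Compounds 1, 2, 6 and 15 and all unnumbered reagents are taken to be catalogue chemicals.

## Retrosynthetic overview

1. The target comes from its bis(benzyl ether) by one global hydrogenolysis.
2. Key disconnection: the quaternary C3–CH2(guaiacyl) bond, made by a visible-light double-decarboxylative radical cross-coupling of an α-hydroxy-α-carboxy lactone with the N-acyloxyphthalimide of O-benzylhomovanillic acid. The C4 substituent directs attack to the anti face.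
3. The α-hydroxy acid comes from α-hydroxylation and ester hydrolysis of a malonate-type lactone ester. The ester that activated the cyclopropane becomes the traceless radical handle.
4. The C4–CH2–aryl(syringyl) bond comes from a Cu-catalysed aryl-Grignard opening of a cyclopropane-fused lactone.
5. Ring order: cyclopropane, then γ-lactone, both in one pot from (R)-epichlorohydrin (sole source of chirality) and dimethyl malonate. The cyclopropane is then opened; the lactone is the only ring kept.

## Route

Step 1
Reactants: 1 (R)-epichlorohydrin [(2R)-2-(chloromethyl)oxirane]; 2 dimethyl malonate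
Product: 5 methyl (1S,5R)-2-oxo-3-oxabicyclo[3.1.0]hexane-1-carboxylate, via epoxy malonate 3 (not isolated), via cyclopropylmethanolate 4 (not isolated)
Conditions: NaOMe (1.2 equiv), MeOH, 0 °C → reflux, 18 h
Reagents that add atoms: none
Why: Tandem alkylation/cyclopropanation/lactonisation: malonate opens the epoxide at CH2, the chlorohydrin alkoxide recloses to epoxide 3, a second deprotonation gives 3-exo-tet ring closure with inversion to 4, and the alkoxide lactonises; C5 comes from the purchased stereocentre, C1 is fixed by the obligatory cis ring fusion, and about 95% ee or better is expected because the minor direct chloride-displacement path gives the enantiomer.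

Step 2
Reactants: 6 4-bromo-2,6-dimethoxyphenol
Product: 7 2-(benzyloxy)-5-bromo-1,3-dimethoxybenzene
Conditions: BnBr, K2CO3, DMF, 60 °C
Reagents that add atoms: benzyl bromide, BrCc1ccccc1
Why: Williamson ether synthesis (phenoxide SN2 on a benzylic bromide); no stereocentre is involved.

Step 3
Reactants: 7 2-(benzyloxy)-5-bromo-1,3-dimethoxybenzene; 5 methyl (1S,5R)-2-oxo-3-oxabicyclo[3.1.0]hexane-1-carboxylate
Product: 10 methyl (4R)-4-{[4-(benzyloxy)-3,5-dimethoxyphenyl]methyl}-2-oxooxolane-3-carboxylate (C3 epimers, trans major), via arylmagnesium bromide 8 (not isolated), via bromomagnesium enolate 9 (not isolated)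
Conditions: Mg, THF, 45 °C; then 5, CuI (10 mol%), THF, −30 → 0 °C; 1 M HCl
Reagents that add atoms: none
Why: Cu-catalysed homoconjugate (SN2-type) addition of the aryl Grignard to the doubly activated cyclopropane at its unhindered CH2, as established for alkyl Grignards on this lactone; no bond to the C–H stereocentre is broken, so it becomes C4 unchanged, and C3 is epimerisable and irrelevant.

Step 4
Reactants: 10 methyl (4R)-4-{[4-(benzyloxy)-3,5-dimethoxyphenyl]methyl}-2-oxooxolane-3-carboxylate
Product: 12 methyl (4S)-4-{[4-(benzyloxy)-3,5-dimethoxyphenyl]methyl}-3-hydroxy-2-oxooxolane-3-carboxylate (C3 epimers), via sodium enolate 11 (not isolated)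
Conditions: NaH, THF, 0 °C; racemic 2-(benzenesulfonyl)-3-phenyloxaziridine, −78 → 0 °C; 1 M HCl
Reagents that add atoms: 2-(benzenesulfonyl)-3-phenyloxaziridine, O=S(=O)(c1ccccc1)N1OC1c1ccccc1
Why: Davis-type electrophilic hydroxylation of the stabilised malonate enolate, with oxygen delivered mainly anti to the C4 group; the C3 configuration is erased in step 7, so its ratio does not matter (the C4 descriptor changes to S only through CIP priorities).

Step 5
Reactants: 12 methyl (4S)-4-{[4-(benzyloxy)-3,5-dimethoxyphenyl]methyl}-3-hydroxy-2-oxooxolane-3-carboxylate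
Product: 14 (4S)-4-{[4-(benzyloxy)-3,5-dimethoxyphenyl]methyl}-3-hydroxy-2-oxooxolane-3-carboxylic acid (C3 epimers), via dilithium dicarboxylate 13 (not isolated)
Conditions: LiOH·H2O (3.5 equiv), THF/H2O 3:1, 0 °C → rt; then 2 M HCl to pH 1, 35 °C
Reagents that add atoms: lithium hydroxide, [Li+].[OH-]
Why: Saponification of the methyl ester and lactone followed by acid-driven relactonisation of the γ-hydroxy diacid (favoured by the gem-dicarboxyl effect); either carboxyl may close because C3 becomes planar in step 7, and the tartronic-type half-acid does not decarboxylate below about 80 °C.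

Step 6
Reactants: 15 [4-(benzyloxy)-3-methoxyphenyl]acetic acid
Product: 17 1,3-dioxoisoindolin-2-yl [4-(benzyloxy)-3-methoxyphenyl]acetate, via O-acylisourea 16 (not isolated)
Conditions: N-hydroxyphthalimide, DIC, DMAP (5 mol%), CH2Cl2, 0 °C → rt
Reagents that add atoms: N-hydroxyphthalimide, O=C1c2ccccc2C(=O)N1O
Why: Carbodiimide (Steglich-type) esterification to the redox-active ester; no stereocentre is involved.

Step 7
Reactants: 14 (4S)-4-{[4-(benzyloxy)-3,5-dimethoxyphenyl]methyl}-3-hydroxy-2-oxooxolane-3-carboxylic acid; 17 1,3-dioxoisoindolin-2-yl [4-(benzyloxy)-3-methoxyphenyl]acetate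
Product: 20 (3S,4S)-3-{[4-(benzyloxy)-3-methoxyphenyl]methyl}-4-{[4-(benzyloxy)-3,5-dimethoxyphenyl]methyl}-3-hydroxyoxolan-2-one, via lactone radical 18 (not isolated), via benzyl radical 19 (not isolated)
Conditions: 17 (1.3 equiv), [Ir(dF(CF3)ppy)2(dtbbpy)]PF6 (1 mol%), Cs2CO3 (10 mol%), degassed DMSO/MeCN 1:1 (0.05 M), 450 nm LEDs, 20 °C
Reagents that add atoms: none
Why: Proposed new method: a redox-neutral, oxidant-free double-decarboxylative radical–radical C(sp3)–C(sp3) cross-coupling in which one photocatalyst turnover makes both partners — excited trivalent iridium (about +1.2 V vs SCE) oxidises the carboxylate of 14 (about +1.0 V) to the planar captodative C3 radical 18 with loss of CO2, the resulting divalent iridium (about −1.4 V) reduces ester 17 (about −1.3 V) to benzyl radical 19, CO2 and phthalimide anion, and that anion deprotonates the next molecule of 14, so no stoichiometric base or oxidant is present that would turn 18 into an enolisable keto lactone; hindered, stabilised 18 self-terminates slowly and captures transient 19 (persistent-radical effect) on the face anti to the C4 arylmethyl group, which sets C3 as S with the two benzyl groups trans and the OH cis to the C4 substituent; the closest known reaction types are photoredox oxidative decarboxylation of α-oxy acids, reductive fragmentation of N-acyloxyphthalimides, ketyl–benzyl radical cross-couplings and nickel-mediated double-decarboxylative sp3–sp3 couplings, none shown for a tertiary α-hydroxy malonic half-acid forming a fully substituted carbinol stereocentre.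

Step 8
Reactants: 20 (3S,4S)-3-{[4-(benzyloxy)-3-methoxyphenyl]methyl}-4-{[4-(benzyloxy)-3,5-dimethoxyphenyl]methyl}-3-hydroxyoxolan-2-one
Product: 21 (3S,4S)-3-hydroxy-3-[(4-hydroxy-3-methoxyphenyl)methyl]-4-[(4-hydroxy-3,5-dimethoxyphenyl)methyl]oxolan-2-one
Conditions: H2 (1 atm), Pd/C (10 wt%), EtOAc/EtOH 1:1, rt
Reagents that add atoms: none
Why: Hydrogenolysis of the two aryl benzyl ethers over palladium; the lactone, the non-benzylic tertiary alcohol, the aryl methyl ethers and both stereocentres are untouched.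

## Compound list

1 | (R)-epichlorohydrin | ClC[C@H]1CO1 | starting material
2 | dimethyl malonate | COC(=O)CC(=O)OC | starting material
3 | dimethyl 2-{[(2R)-oxiran-2-yl]methyl}propanedioate (not isolated) | COC(=O)C(C(=O)OC)C[C@@H]1CO1 | intermediate
4 | sodium [(1R)-2,2-bis(methoxycarbonyl)cyclopropyl]methanolate (not isolated) | COC(=O)C1(C(=O)OC)C[C@H]1C[O-].[Na+] | intermediate
5 | methyl (1S,5R)-2-oxo-3-oxabicyclo[3.1.0]hexane-1-carboxylate | COC(=O)[C@]12C[C@H]1COC2=O | intermediate
6 | 4-bromo-2,6-dimethoxyphenol | COc1cc(Br)cc(OC)c1O | starting material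
7 | 2-(benzyloxy)-5-bromo-1,3-dimethoxybenzene | COc1cc(Br)cc(OC)c1OCc1ccccc1 | intermediate
8 | [4-(benzyloxy)-3,5-dimethoxyphenyl]magnesium bromide (not isolated) | COc1cc([Mg]Br)cc(OC)c1OCc1ccccc1 | intermediate
9 | bromomagnesium enolate of 10, (4R) (not isolated) | COC(=O)C1=C(O[Mg]Br)OC[C@@H]1Cc1cc(OC)c(OCc2ccccc2)c(OC)c1 | intermediate
10 | methyl (4R)-4-{[4-(benzyloxy)-3,5-dimethoxyphenyl]methyl}-2-oxooxolane-3-carboxylate (C3 epimers) | COC(=O)C1C(=O)OC[C@@H]1Cc1cc(OC)c(OCc2ccccc2)c(OC)c1 | intermediate
11 | sodium enolate of 10, (4R) (not isolated) | COC(=O)C1=C([O-])OC[C@@H]1Cc1cc(OC)c(OCc2ccccc2)c(OC)c1.[Na+] | intermediate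
12 | methyl (4S)-4-{[4-(benzyloxy)-3,5-dimethoxyphenyl]methyl}-3-hydroxy-2-oxooxolane-3-carboxylate (C3 epimers) | COC(=O)C1(O)C(=O)OC[C@@H]1Cc1cc(OC)c(OCc2ccccc2)c(OC)c1 | intermediate
13 | dilithium 2-hydroxy-2-[(2S)-1-[4-(benzyloxy)-3,5-dimethoxyphenyl]-3-hydroxypropan-2-yl]propanedioate (not isolated) | [Li+].[Li+].[O-]C(=O)C(O)(C(=O)[O-])[C@H](CO)Cc1cc(OC)c(OCc2ccccc2)c(OC)c1 | intermediate
14 | (4S)-4-{[4-(benzyloxy)-3,5-dimethoxyphenyl]methyl}-3-hydroxy-2-oxooxolane-3-carboxylic acid (C3 epimers) | OC(=O)C1(O)C(=O)OC[C@@H]1Cc1cc(OC)c(OCc2ccccc2)c(OC)c1 | intermediate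
15 | [4-(benzyloxy)-3-methoxyphenyl]acetic acid | COc1cc(CC(=O)O)ccc1OCc1ccccc1 | starting material
16 | O-acylisourea of 15 with DIC (not isolated) | CC(C)N=C(NC(C)C)OC(=O)Cc1ccc(OCc2ccccc2)c(OC)c1 | intermediate
17 | 1,3-dioxoisoindolin-2-yl [4-(benzyloxy)-3-methoxyphenyl]acetate | COc1cc(CC(=O)ON2C(=O)c3ccccc3C2=O)ccc1OCc1ccccc1 | intermediate
18 | (4S)-4-{[4-(benzyloxy)-3,5-dimethoxyphenyl]methyl}-3-hydroxy-2-oxooxolan-3-yl radical (not isolated) | O[C]1C(=O)OC[C@@H]1Cc1cc(OC)c(OCc2ccccc2)c(OC)c1 | intermediate
19 | [4-(benzyloxy)-3-methoxyphenyl]methyl radical (not isolated) | [CH2]c1ccc(OCc2ccccc2)c(OC)c1 | intermediate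
20 | (3S,4S)-3-{[4-(benzyloxy)-3-methoxyphenyl]methyl}-4-{[4-(benzyloxy)-3,5-dimethoxyphenyl]methyl}-3-hydroxyoxolan-2-one | COc1cc(C[C@@]2(O)C(=O)OC[C@@H]2Cc2cc(OC)c(OCc3ccccc3)c(OC)c2)ccc1OCc1ccccc1 | intermediate
21 | (3S,4S)-3-hydroxy-3-[(4-hydroxy-3-methoxyphenyl)methyl]-4-[(4-hydroxy-3,5-dimethoxyphenyl)methyl]oxolan-2-one (CNP0315014.1) | COc1cc(C[C@@]2(O)C(=O)OC[C@@H]2Cc2cc(OC)c(O)c(OC)c2)ccc1O | target

## Step count and risk

Total steps: 8. Longest linear sequence: 6 (steps 1, 3, 4, 5, 7, 8 from (R)-epichlorohydrin).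

**Step 7 (the proposed new photochemical coupling).** Likely failure modes are benzyl homodimer, disproportionation or oxidation of radical 18 to the enolised keto lactone (which would erase C4), and modest facial selectivity. The fallback uses known chemistry and sets out from 14. Heating 14 in DMSO at 100 °C decarboxylates it to (4S)-4-{[4-(benzyloxy)-3,5-dimethoxyphenyl]methyl}-3-hydroxyoxolan-2-one F5 (either C3 epimer serves). Double deprotonation with LiN(i-Pr)2 (2.2 equiv) in THF/DMPU at −78 °C gives the dilithium enediolate of F5, F6. Alkylation with purchased 4-(benzyloxy)-3-methoxybenzyl bromide (COc1cc(CBr)ccc1OCc1ccccc1) proceeds anti to the C4 substituent, the established ionic dianion benzylation of α-hydroxy-β-benzylbutyrolactones. The route is rejoined at 20.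

**Step 3 (Cu-catalysed aryl-Grignard opening).** The electron-rich aryl Grignard may attack the lactone or ester carbonyl, or open the cyclopropane sluggishly. The fallback sets out from 5 and replaces the organometallic nucleophile by two electrophiles. MgI2 in THF at 60 °C opens the activated cyclopropane at CH2 to give methyl (4R)-4-(iodomethyl)-2-oxooxolane-3-carboxylate F1. A nickel-catalysed reductive cross-electrophile coupling of F1 with aryl bromide 7 (NiBr2(dme), 4,4'-di-tert-butyl-2,2'-bipyridine, Zn, DMA, 60 °C) then forms the CH2–aryl bond. The route is rejoined at 10.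

**Step 5 (saponification and relactonisation).** The hindered ester may hydrolyse slowly, or the half-acid may decarboxylate during acidic ring closure. The fallback avoids base and lactone opening by changing the ester from the outset; it sets out from 1.
- Reaction of 1 with di-tert-butyl malonate (CC(C)(C)OC(=O)CC(=O)OC(C)(C)C; KOt-Bu, t-BuOH, 50 °C) gives tert-butyl (1R,5R)-2-oxo-3-oxabicyclo[3.1.0]hexane-1-carboxylate F2. Its spatial arrangement is that of 5; the C1 descriptor changes only because the tert-butyl ester outranks the lactone carbonyl.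
- Opening with Grignard 8 and CuI as before gives tert-butyl (4R)-4-{[4-(benzyloxy)-3,5-dimethoxyphenyl]methyl}-2-oxooxolane-3-carboxylate F3.
- Enolate hydroxylation as before gives tert-butyl (4S)-4-{[4-(benzyloxy)-3,5-dimethoxyphenyl]methyl}-3-hydroxy-2-oxooxolane-3-carboxylate F4.
- Acidolysis (TFA/CH2Cl2 1:4, Et3SiH, 0 °C) unmasks the acid with the lactone intact. The route is rejoined at 14.

## Further compounds

F1 | step 3 | methyl (4R)-4-(iodomethyl)-2-oxooxolane-3-carboxylate | COC(=O)C1C(=O)OC[C@@H]1CI
F2 | step 5 | tert-butyl (1R,5R)-2-oxo-3-oxabicyclo[3.1.0]hexane-1-carboxylate | CC(C)(C)OC(=O)[C@]12C[C@H]1COC2=O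
F3 | step 5 | tert-butyl (4R)-4-{[4-(benzyloxy)-3,5-dimethoxyphenyl]methyl}-2-oxooxolane-3-carboxylate | CC(C)(C)OC(=O)C1C(=O)OC[C@@H]1Cc1cc(OC)c(OCc2ccccc2)c(OC)c1
F4 | step 5 | tert-butyl (4S)-4-{[4-(benzyloxy)-3,5-dimethoxyphenyl]methyl}-3-hydroxy-2-oxooxolane-3-carboxylate | CC(C)(C)OC(=O)C1(O)C(=O)OC[C@@H]1Cc1cc(OC)c(OCc2ccccc2)c(OC)c1
F5 | step 7 | (4S)-4-{[4-(benzyloxy)-3,5-dimethoxyphenyl]methyl}-3-hydroxyoxolan-2-one | OC1C(=O)OC[C@@H]1Cc1cc(OC)c(OCc2ccccc2)c(OC)c1
F6 | step 7 | dilithium enediolate of F5 | [Li+].[Li+].[O-]C1=C([O-])OC[C@@H]1Cc1cc(OC)c(OCc2ccccc2)c(OC)c1
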